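**Remarks on the chemistry**

- Assumption: methoxyacetylene 16 is bought as a cold solution or, where it is not stocked, made in one operation from chloroacetaldehyde dimethyl acetal and NaNH2; every intermediate that has a stereocentre is racemic and the target is achiral.
- Abbreviation used in names: ArCD = 2,4-bis(benzyloxy)-3-[4-(benzyloxy)-2-methoxy-6-methylbenzoyl]-6-methoxyphenyl (benzylated ring C carrying ring D through K2, attached through its bridge carbon).
- Atom labels: ring A is a1 (C–OMe), a2 (CH), a3 (C–OH), a4 (C–K1), a5 (C–OH), a6 (C–CH2); ring C is c1–c6 in the same sense; K1 joins rings A and B, K2 joins rings C and D.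

## Structural features

The target is an achiral bis-benzophenone in which ring A (bound to ring B through K1) and ring C (bound to ring D through K2) are joined by a single CH2 between a6 and c6. Rings A and C are hexasubstituted phloroglucinols of identical pattern: methoxy para to the ketone, two hydroxyls flanking the ketone, and the bridge between the methoxy carbon and one hydroxyl carbon. Rings B and D are orsellinoyl units that differ only in the methyl ether that ring D carries ortho to K2. There are no stereocentres, but both ketones are tetra-ortho-substituted and twisted, so they are hard to form and slow to react. The fragile elements are the seven free phenols, the doubly activated diarylmethane (cleavable through an ortho-quinone methide), the 2-hydroxy-2'-methoxybenzophenone motif of the C–D half (xanthone closure under hot base), and the ketones during hydrogenolysis. The real difficulty is that the two halves are almost the same, so any one-carbon condensation is statistical and any electrophilic substitution on a monomethyl phloroglucinol has competing sites. The key step exploits ring A: its three oxygens at a1, a3 and a5 arrive as three different groups and its bridge carbon a6 lies between a1 and a5, a pattern that a 3-methoxy-4-(arylmethyl)cyclobutenone (a5, a6, a1, a2) and a C-silyl ynol ether (a3, a4) write in one operation, with a silyl handle at a4 where K1 must go. The two annulation partners and the annulation product were traced atom by atom through the mechanism and their structures need no change.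

## Logic of the disconnections

**37 from 36.** Five O–CH2Ph bonds are cut. Benzyl is the one group that survives acid chlorides, ketenes, organolithiums, fluoride and heat and is then removed without acid or base. The demand is that hydrogenolysis spares two diaryl ketones.

**36 from 33 (through 34 and 35).** The a4–K1 bond is cut. An intermolecular acylation at a4 would have to join two di-ortho-substituted partners and distinguish a4 from a2. The aroyl group is therefore placed on the a5 oxygen (33) and moved to a carbanion at a4 by a 1,3 O→C shift. This reduces the problem to one O-acylation and one carbon–halogen bond. The demand is that halogen–metal exchange outruns attack on K2 and on the ester.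

**33 from 31 and 30 (through 32).** The ester C–O bond is cut. 30 comes from 1 in two steps (through 29). The demand is an esterification between two hindered partners.

**31 from 28.** The C–I bond at a4 is traced back to a C–Si bond. Ipso substitution puts the halogen where the silicon was, so no directing effect has to be trusted. The demand is that ipso attack beats substitution at a2.

**28 from 19 and 23.** The a4–a5 and a2–a3 bonds are cut, and a5–a6 is traced back to the four-membered ring of 19. The whole of ring A, with its three differentiated oxygens, the bridge and the a4 handle, falls to a cyclobutenone and an alkyne. The demand is correct orientation of the ketene–alkyne union and tolerance of K2.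

**23 from 20.** The O–Si bond and the oxygen-bearing alkyne carbon are removed. The ynolate is assembled from a lithiated silyldiazomethane and CO, so the C-silyl group is present from the start.

**19 from 15 and 16 (through 17 and 18).** The C1–C2 and C3–C4 bonds of the cyclobutenone are cut to a monoalkylketene and an alkoxyalkyne. This places the methoxy at C3 and the arylmethyl group at C4 by polarity alone. The demand is that the ketene is trapped faster than it dimerises.

**15 from 14, and 14 from 12 and 13.** The c6–CH2 bond is cut as an sp2–sp3 cross-coupling. An acid-mediated hydroarylation was set aside because strong acid endangers the ring D benzyl ether. The coupling brings in the bridge carbon, a6 and a5 as one three-carbon unit under neutral conditions.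

**12 from 11, and 11 from 10.** Two O–benzyl bonds and one C–I bond are cut. In 10 the two free positions of ring C are equivalent and ring C is far more electron-rich than ring D, so halogenation has a single outcome.

**10 from 9, and 9 from 6 and 4 (through 8 and 7); 6 from 5.** The c4–K2 bond is cut. Acylating 5 directly would give regioisomers. Metalation between two acetal ethers fixes the site, and the hindered ketone cannot over-react.

**4 from 3, 3 from 2, 2 from 1.** Three C–O bonds are cut in the order allowed by the hydrogen bond in 1: first the carboxyl and para oxygen, then the ortho oxygen (the permanent methyl ether of ring D), then the ester.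

## Other disconnections considered

**Alternative 1:** The cut is through the b1–K1 and b2–CH2 bonds of ring B. Fluoride would convert the ortho-silylaryl triflate A2 into an aryne, and the enolate of the ring A β-ketoester A1 would insert it into its C–C bond to give A3.

- In its favour: one mild step makes the tetra-ortho-substituted ketone K1 and sets the future methyl beside it. The 3-alkoxy aryne directs the nucleophile to the carbon remote from oxygen, so the regiochemistry is sound. No organolithium is used in the presence of K2.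
- Against it here: A1 already contains the complete hexasubstituted ring A with its bridge, so the central problem is left unsolved. The ketone of A1 is flanked by two benzyloxy groups, so ring closure of the aryl anion onto it may lose to simple arylation. The CH2CO2tBu group must afterwards be cleaved and decarboxylated next to a ketone, where closure to an isocoumarin-type lactone is a risk.
- Comparison: on K1 formation, one step against three (steps 16–18), this alternative is the better. On structure it attaches ring B where the chosen plan builds ring A, so it is the weaker on the real difficulty. On step economy the methyl unmasking cancels the gain, and the late stages are about equal.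

**Alternative 2:** The cut is the b1–b2 bond. The 1-aryl-1,3,5,7-tetraketone A4 would close under mild base by aldol attack of C2 on the methyl ketone to give A5.

- In its favour: it is biomimetic, ring B arrives with its methyl and both hydroxyls free, no ring B protecting groups are needed, and A5 is one hydrogenolysis from the target. That end-game is shorter than the chosen plan's and is the better on that point. Regiochemistry follows from the greater electrophilicity of the methyl ketone over the hindered aryl ketone, which is at least as predictable as the ketene–alkyne orientation.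
- Against it here: A4 again presupposes the complete ring A. Its assembly needs acyl transfer from a carbonyl flanked by two ortho substituents to a polyketide enolate, and such polyketones are prone to other cyclisation modes (pyranone formation, attack on the aryl ketone).
- Comparison: the mechanism is ionic and under thermodynamic influence, against a pericyclic cascade. Structurally it does not address the bridge. Overall step count would be governed by the unknown route to A4.

**Alternative 3:** The cut is the c4–c5 bond of ring C. This bond joins the K2-bearing carbon to the hydroxyl carbon beside the bridge carbon; the c5–c6 bond is already present as C2–C3 of the pyranone and is not made in this step. Mg(OMe)2 would open the pyranone A6 and the doubly activated CH2 would attack the ester carbon to give A7.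

- In its favour: like the chosen plan it builds a hexasubstituted phloroglucinol with the bridge already in place. It is the better in two respects: the ketone K2 is delivered in the same step, and the oxygen pattern follows from the connectivity of the chain with no orientation to control. A7 is one hydrogenolysis from the target.
- Against it here: A6 must carry the whole A–B benzophenone on C3 and a ring D aroylmethyl group on C6, and both need bond formations at hindered centres. The ester that must be attacked is a vinylogous carbonate on a tetrasubstituted alkene, so reclosure to the pyranone competes. Hot basic methanol also threatens xanthone closure in the D-ring ketone.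
- Comparison: both plans are ring constructions and are equal on structure. The chosen plan is neutral and thermal, where this one is a reversible base-mediated condensation. Late-stage step economy favours this alternative; the route to A6 does not.

Key step: step 13

## Steps

Step 1
Reactants: 1 orsellinic acid (2,4-dihydroxy-6-methylbenzoic acid)
Product: 2 benzyl 4-(benzyloxy)-2-hydroxy-6-methylbenzoate
Conditions: BnBr (2.1 equiv), K2CO3, DMF, rt
Reagents that add atoms: benzyl bromide, BrCc1ccccc1
Why: Williamson-type O-alkylation of the carboxylate and of the free para hydroxyl; the ortho hydroxyl is hydrogen-bonded to the carbonyl and should remain untouched with two equivalents of halide at room temperature.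

Step 2
Reactants: 2 benzyl 4-(benzyloxy)-2-hydroxy-6-methylbenzoate
Product: 3 benzyl 4-(benzyloxy)-2-methoxy-6-methylbenzoate
Conditions: MeI, K2CO3, DMF, 50 °C
Reagents that add atoms: iodomethane, CI
Why: Williamson O-methylation; warming and a small electrophile overcome the hydrogen bond and install the ring D methyl ether that stays to the end.

Step 3
Reactants: 3 benzyl 4-(benzyloxy)-2-methoxy-6-methylbenzoate
Product: 4 4-(benzyloxy)-2-methoxy-6-methylbenzoic acid
Conditions: KOH, DMSO/H2O, 90 °C; then HCl (1 M)
Reagents that add atoms: potassium hydroxide, [K+].[OH-]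
Why: Saponification of a di-ortho-substituted benzoate needs poorly solvated hydroxide and heat (cleavage at the acyl carbon is assumed); the aryl ethers are inert.

Step 4
Reactants: 5 5-methoxyresorcinol
Product: 6 1-methoxy-3,5-bis(methoxymethoxy)benzene
Conditions: MOMCl, iPr2NEt, CH2Cl2, 0 °C → rt
Reagents that add atoms: chloromethyl methyl ether, COCCl
Why: Acetal-type O-alkylation; the methoxymethyl ethers are chosen as strong ortho-directing groups that are later removed under conditions harmless to benzyl ethers.

Step 5
Reactants: 4 4-(benzyloxy)-2-methoxy-6-methylbenzoic acid, 6 1-methoxy-3,5-bis(methoxymethoxy)benzene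
Product: 9 [4-(benzyloxy)-2-methoxy-6-methylphenyl][4-methoxy-2,6-bis(methoxymethoxy)phenyl]methanone, via acid chloride 7 (not isolated), via aryllithium 8 (not isolated)
Conditions: 4, (COCl)2, DMF (cat.), CH2Cl2, rt, concentrate; 6, n-BuLi, THF, 0 °C; then 7, THF, −78 → 0 °C
Reagents that add atoms: none
Why: Directed ortho-metalation should occur at the position between the two acetal ethers, which is doubly coordinated and the most acidic, and not next to the methoxy group. Acylation of the aryllithium by the hindered aroyl chloride stops at the ketone because the tetra-ortho-substituted carbonyl cannot accept a second nucleophile.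

Step 6
Reactants: 9 [4-(benzyloxy)-2-methoxy-6-methylphenyl][4-methoxy-2,6-bis(methoxymethoxy)phenyl]methanone
Product: 10 [4-(benzyloxy)-2-methoxy-6-methylphenyl](2,6-dihydroxy-4-methoxyphenyl)methanone
Conditions: HCl (3 M aq.), MeOH, 50 °C
Reagents that add atoms: none
Why: Acid-catalysed acetal methanolysis; the formaldehyde equivalent leaves as dimethoxymethane and cannot attack the electron-rich ring, and benzyl and methyl ethers are stable.

Step 7
Reactants: 10 [4-(benzyloxy)-2-methoxy-6-methylphenyl](2,6-dihydroxy-4-methoxyphenyl)methanone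
Product: 11 [4-(benzyloxy)-2-methoxy-6-methylphenyl](2,6-dihydroxy-3-iodo-4-methoxyphenyl)methanone
Conditions: NIS (1.0 equiv), DMF, −20 → 0 °C
Reagents that add atoms: N-iodosuccinimide, O=C1CCC(=O)N1I
Why: Electrophilic aromatic iodination; the free resorcinol ring C is far more nucleophilic than ring D and its two open positions are equivalent, so one equivalent at low temperature should give a single mono-iodide.

Step 8
Reactants: 11 [4-(benzyloxy)-2-methoxy-6-methylphenyl](2,6-dihydroxy-3-iodo-4-methoxyphenyl)methanone
Product: 12 [2,6-bis(benzyloxy)-3-iodo-4-methoxyphenyl][4-(benzyloxy)-2-methoxy-6-methylphenyl]methanone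
Conditions: BnBr (2.5 equiv), K2CO3, DMF, 40 °C
Reagents that add atoms: benzyl bromide, BrCc1ccccc1
Why: Williamson benzylation of both phenols; the temperature is kept low so that a phenoxide does not displace the ring D methoxy group (xanthone closure).

Step 9
Reactants: 12 [2,6-bis(benzyloxy)-3-iodo-4-methoxyphenyl][4-(benzyloxy)-2-methoxy-6-methylphenyl]methanone, 13 (3-ethoxy-3-oxopropyl)zinc bromide
Product: 14 ethyl 3-(ArCD)propanoate
Conditions: Pd(OAc)2 (3 mol %), SPhos (6 mol %), THF, 50 °C
Reagents that add atoms: none
Why: Negishi coupling of an sp3 zinc homoenolate with a di-ortho-substituted aryl iodide; the bulky biaryl phosphine supports oxidative addition and reductive elimination at the crowded centre, and the organozinc ignores the hindered ketone. The reagent's zinc-bearing carbon becomes the bridge CH2, its C2 becomes a6 and its ester carbon becomes a5.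

Step 10
Reactants: 14 ethyl 3-(ArCD)propanoate
Product: 15 3-(ArCD)propanoic acid
Conditions: LiOH, THF/MeOH/H2O, rt; then HCl (1 M)
Reagents that add atoms: lithium hydroxide, [Li+].[OH-]
Why: Ordinary saponification of an unhindered ethyl ester.

Step 11
Reactants: 15 3-(ArCD)propanoic acid, 16 methoxyacetylene
Product: 19 racemic 3-methoxy-4-(ArCD-methyl)cyclobut-2-en-1-one, via acid chloride 17 (not isolated), via ketene 18 (not isolated)
Conditions: (COCl)2, DMF (cat.), CH2Cl2, rt, concentrate; slow addition to 16 (5 equiv), Et3N, Et2O, 0 °C → rt (closed vessel)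
Reagents that add atoms: none
Why: Dehydrochlorination gives the monoalkylketene, which undergoes thermal [2+2] cycloaddition with the alkoxyalkyne. The unsubstituted, nucleophilic alkyne carbon bonds to the ketene carbonyl carbon, so methoxy ends at C3 and the arylmethyl group at C4. C4 forms as a racemic centre that the key step erases, and both ortho positions of ring C are blocked, so the acid chloride cannot close to an indanone.

Step 12
Reactants: 20 (trimethylsilyl)diazomethane
Product: 23 triisopropyl{[(trimethylsilyl)ethynyl]oxy}silane, via lithiated diazomethane 21 (not isolated), via lithium ynolate 22 (not isolated)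
Conditions: n-BuLi, THF, −78 °C; CO (1 atm), −78 °C; TIPSCl, −78 → 0 °C
Reagents that add atoms: carbon monoxide, [C-]#[O+]; chlorotriisopropylsilane, CC(C)[Si](Cl)(C(C)C)C(C)C
Why: The lithiated silyldiazomethane captures CO and loses N2 to give the C-silyl lithium ynolate, and the bulky chlorosilane silylates it on oxygen (ynolate O-silylation) to give the ynol silyl ether.

Step 13
Reactants: 19 racemic 3-methoxy-4-(ArCD-methyl)cyclobut-2-en-1-one, 23 triisopropyl{[(trimethylsilyl)ethynyl]oxy}silane
Product: 28 2-(ArCD-methyl)-3-methoxy-5-(triisopropylsilyloxy)-6-(trimethylsilyl)phenol, via vinylketene 24 (not isolated), via vinylcyclobutenone 25 (not isolated), via dienylketene 26 (not isolated), via cyclohexadienone 27 (not isolated)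
Conditions: 23 (1.5 equiv), PhMe, 80 °C, then 110 °C (sealed tube)
Reagents that add atoms: none
Why: Heating opens 19 by four-electron electrocyclic cleavage of its C1–C4 bond to the 3-methoxy vinylketene 24, the arylmethyl group turning outward. The ynol ether adds to the ketene in a [2+2] cycloaddition in which its silyl-bearing carbon bonds to the ketene carbonyl carbon (a4–a5) and its oxygen-bearing carbon to the ketene α-carbon (a2–a3), giving 25. A second, reversible four-electron opening of 25 gives the dienylketene 26 with the ketene and the methoxyvinyl arm cis; ring A is then closed by a thermally allowed disrotatory six-electron electrocyclisation that re-forms a5–a6, and dienone 27 aromatises by tautomerisation. The closest known reaction type is the Danheiser benzannulation of cyclobutenones with siloxyalkynes to resorcinol monosilyl ethers; here the 3-methoxy group turns the product into a fully differentiated phloroglucinol. No stereocentre is created and the one in 19 is erased. The selectivity needed is the orientation of the ketene–alkyne union: the oxygen lone pair makes the remote alkyne carbon the nucleophile, and the positive charge developing on the oxygen-bearing carbon is further stabilised by the β-silicon, so the silyl group reinforces the polarisation at the cost of some steric retardation. Chemoselectivity rests on the ketene preferring the electron-rich alkyne over the tetra-ortho-substituted ketone K2, the ethers and itself, which the excess of 23 supports.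

Step 14
Reactants: 1 orsellinic acid (2,4-dihydroxy-6-methylbenzoic acid)
Product: 29 benzyl 2,4-bis(benzyloxy)-6-methylbenzoate
Conditions: BnBr (3.5 equiv), K2CO3, DMF, 60 °C
Reagents that add atoms: benzyl bromide, BrCc1ccccc1
Why: Exhaustive Williamson benzylation; excess halide and heat also alkylate the hydrogen-bonded ortho hydroxyl.

Step 15
Reactants: 29 benzyl 2,4-bis(benzyloxy)-6-methylbenzoate
Product: 30 2,4-bis(benzyloxy)-6-methylbenzoic acid
Conditions: KOH, DMSO/H2O, 90 °C; then HCl (1 M)
Reagents that add atoms: potassium hydroxide, [K+].[OH-]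
Why: Saponification of the hindered benzoate as in step 3 (cleavage at the acyl carbon is assumed); the benzyl aryl ethers are inert.

Step 16
Reactants: 28 2-(ArCD-methyl)-3-methoxy-5-(triisopropylsilyloxy)-6-(trimethylsilyl)phenol
Product: 31 2-(ArCD-methyl)-6-iodo-3-methoxy-5-(triisopropylsilyloxy)phenol
Conditions: ICl (1.0 equiv), CH2Cl2, −78 °C
Reagents that add atoms: iodine monochloride, ClI
Why: Electrophilic ipso-iododesilylation; attack at the silyl-bearing a4 is activated by the ortho hydroxyl, the ortho silyloxy and the para methoxy groups and by β-silicon stabilisation of the arenium ion, and loss of the silyl cation is faster than loss of a proton from the one competing site a2. No acid is released, so the silyl ether should survive.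

Step 17
Reactants: 31 2-(ArCD-methyl)-6-iodo-3-methoxy-5-(triisopropylsilyloxy)phenol, 30 2,4-bis(benzyloxy)-6-methylbenzoic acid
Product: 33 2-(ArCD-methyl)-6-iodo-3-methoxy-5-(triisopropylsilyloxy)phenyl 2,4-bis(benzyloxy)-6-methylbenzoate, via acid chloride 32 (not isolated)
Conditions: 30, (COCl)2, DMF (cat.), CH2Cl2, rt, concentrate; 31, NaH, THF, 0 °C; then 32, 0 °C → rt
Reagents that add atoms: none
Why: O-acylation of a phenoxide by an aroyl chloride; the sodium phenoxide is used because both partners are di-ortho-substituted and a neutral phenol would react too slowly.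

Step 18
Reactants: 33 2-(ArCD-methyl)-6-iodo-3-methoxy-5-(triisopropylsilyloxy)phenyl 2,4-bis(benzyloxy)-6-methylbenzoate
Product: 36 [2,4-bis(benzyloxy)-6-methylphenyl][3-(ArCD-methyl)-2,6-dihydroxy-4-methoxyphenyl]methanone, via aryllithium 34 (not isolated), via silyl ether ketone 35 (not isolated)
Conditions: n-BuLi (1.05 equiv), THF, −100 → −78 °C; AcOH (2 equiv); then TBAF, THF, 0 °C
Reagents that add atoms: none
Why: Iodine–lithium exchange is faster than addition of the alkyllithium to the hindered ester or to the tetra-ortho-substituted ketone K2. The aryllithium at a4 attacks the neighbouring ester carbonyl and the a5–O acyl bond breaks (anionic ortho-Fries rearrangement, 1,3 O→C acyl shift), which forms K1. Buffered fluoride then cleaves the aryl silyl ether in the same flask.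

Step 19
Reactants: 36 [2,4-bis(benzyloxy)-6-methylphenyl][3-(ArCD-methyl)-2,6-dihydroxy-4-methoxyphenyl]methanone
Product: 37 (2,4-dihydroxy-6-methylphenyl)[2,6-dihydroxy-3-{[2,4-dihydroxy-3-(4-hydroxy-2-methoxy-6-methylbenzoyl)-6-methoxyphenyl]methyl}-4-methoxyphenyl]methanone (target)
Conditions: H2 (1 atm), Pd/C (10%), EtOAc/MeOH, rt
Reagents that add atoms: none
Why: Hydrogenolysis of five aryl benzyl ethers; the two diaryl ketones are tetra-ortho-substituted, twisted and hydrogen-bonded, which should protect them from reduction at one atmosphere and room temperature.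

## Compound list

1 | orsellinic acid (2,4-dihydroxy-6-methylbenzoic acid) | Cc1cc(O)cc(O)c1C(=O)O | starting material
2 | benzyl 4-(benzyloxy)-2-hydroxy-6-methylbenzoate | Cc1cc(OCc2ccccc2)cc(O)c1C(=O)OCc1ccccc1 | intermediate
3 | benzyl 4-(benzyloxy)-2-methoxy-6-methylbenzoate | COc1cc(OCc2ccccc2)cc(C)c1C(=O)OCc1ccccc1 | intermediate
4 | 4-(benzyloxy)-2-methoxy-6-methylbenzoic acid | COc1cc(OCc2ccccc2)cc(C)c1C(=O)O | intermediate
5 | 5-methoxyresorcinol | COc1cc(O)cc(O)c1 | starting material
6 | 1-methoxy-3,5-bis(methoxymethoxy)benzene | COCOc1cc(OC)cc(OCOC)c1 | intermediate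
7 | 4-(benzyloxy)-2-methoxy-6-methylbenzoyl chloride | COc1cc(OCc2ccccc2)cc(C)c1C(Cl)=O | intermediate
8 | [4-methoxy-2,6-bis(methoxymethoxy)phenyl]lithium | [Li]c1c(OCOC)cc(OC)cc1OCOC | intermediate
9 | [4-(benzyloxy)-2-methoxy-6-methylphenyl][4-methoxy-2,6-bis(methoxymethoxy)phenyl]methanone | COCOc1cc(OC)cc(OCOC)c1C(=O)c1c(C)cc(OCc2ccccc2)cc1OC | intermediate
10 | [4-(benzyloxy)-2-methoxy-6-methylphenyl](2,6-dihydroxy-4-methoxyphenyl)methanone | COc1cc(O)c(C(=O)c2c(C)cc(OCc3ccccc3)cc2OC)c(O)c1 | intermediate
11 | [4-(benzyloxy)-2-methoxy-6-methylphenyl](2,6-dihydroxy-3-iodo-4-methoxyphenyl)methanone | COc1cc(O)c(C(=O)c2c(C)cc(OCc3ccccc3)cc2OC)c(O)c1I | intermediate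
12 | [2,6-bis(benzyloxy)-3-iodo-4-methoxyphenyl][4-(benzyloxy)-2-methoxy-6-methylphenyl]methanone | COc1cc(OCc2ccccc2)c(C(=O)c2c(C)cc(OCc3ccccc3)cc2OC)c(OCc2ccccc2)c1I | intermediate
13 | (3-ethoxy-3-oxopropyl)zinc bromide | CCOC(=O)CC[Zn]Br | starting material
14 | ethyl 3-(ArCD)propanoate | CCOC(=O)CCc1c(OC)cc(OCc2ccccc2)c(C(=O)c2c(C)cc(OCc3ccccc3)cc2OC)c1OCc1ccccc1 | intermediate
15 | 3-(ArCD)propanoic acid | OC(=O)CCc1c(OC)cc(OCc2ccccc2)c(C(=O)c2c(C)cc(OCc3ccccc3)cc2OC)c1OCc1ccccc1 | intermediate
16 | methoxyacetylene | COC#C | starting material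
17 | 3-(ArCD)propanoyl chloride | ClC(=O)CCc1c(OC)cc(OCc2ccccc2)c(C(=O)c2c(C)cc(OCc3ccccc3)cc2OC)c1OCc1ccccc1 | intermediate
18 | 3-(ArCD)prop-1-en-1-one (monoalkylketene) | O=C=CCc1c(OC)cc(OCc2ccccc2)c(C(=O)c2c(C)cc(OCc3ccccc3)cc2OC)c1OCc1ccccc1 | intermediate
19 | racemic 3-methoxy-4-(ArCD-methyl)cyclobut-2-en-1-one | COC1=CC(=O)C1Cc1c(OC)cc(OCc2ccccc2)c(C(=O)c2c(C)cc(OCc3ccccc3)cc2OC)c1OCc1ccccc1 | intermediate
20 | (trimethylsilyl)diazomethane | C[Si](C)(C)C=[N+]=[N-] | starting material
21 | lithio(trimethylsilyl)diazomethane | [Li]C(=[N+]=[N-])[Si](C)(C)C | intermediate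
22 | lithium 2-(trimethylsilyl)ethynolate | [Li]OC#C[Si](C)(C)C | intermediate
23 | triisopropyl{[(trimethylsilyl)ethynyl]oxy}silane | C[Si](C)(C)C#CO[Si](C(C)C)(C(C)C)C(C)C | intermediate
24 | (3Z)-3-methoxy-5-(ArCD)penta-1,3-dien-1-one | O=C=C/C(OC)=C/Cc1c(OC)cc(OCc2ccccc2)c(C(=O)c2c(C)cc(OCc3ccccc3)cc2OC)c1OCc1ccccc1 | intermediate
25 | racemic 4-[(1Z)-1-methoxy-3-(ArCD)prop-1-en-1-yl]-3-(triisopropylsilyloxy)-2-(trimethylsilyl)cyclobut-2-en-1-one | O=C1C([Si](C)(C)C)=C(O[Si](C(C)C)(C(C)C)C(C)C)C1/C(OC)=C/Cc1c(OC)cc(OCc2ccccc2)c(C(=O)c2c(C)cc(OCc3ccccc3)cc2OC)c1OCc1ccccc1 | intermediate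
26 | (3E,5Z)-5-methoxy-7-(ArCD)-3-(triisopropylsilyloxy)-2-(trimethylsilyl)hepta-1,3,5-trien-1-one | O=C=C([Si](C)(C)C)/C(O[Si](C(C)C)(C(C)C)C(C)C)=C\C(OC)=C\Cc1c(OC)cc(OCc2ccccc2)c(C(=O)c2c(C)cc(OCc3ccccc3)cc2OC)c1OCc1ccccc1 | intermediate
27 | racemic 6-(ArCD-methyl)-5-methoxy-3-(triisopropylsilyloxy)-2-(trimethylsilyl)cyclohexa-2,4-dien-1-one | O=C1C([Si](C)(C)C)=C(O[Si](C(C)C)(C(C)C)C(C)C)C=C(OC)C1Cc1c(OC)cc(OCc2ccccc2)c(C(=O)c2c(C)cc(OCc3ccccc3)cc2OC)c1OCc1ccccc1 | intermediate
28 | 2-(ArCD-methyl)-3-methoxy-5-(triisopropylsilyloxy)-6-(trimethylsilyl)phenol | COc1cc(O[Si](C(C)C)(C(C)C)C(C)C)c([Si](C)(C)C)c(O)c1Cc1c(OC)cc(OCc2ccccc2)c(C(=O)c2c(C)cc(OCc3ccccc3)cc2OC)c1OCc1ccccc1 | intermediate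
29 | benzyl 2,4-bis(benzyloxy)-6-methylbenzoate | Cc1cc(OCc2ccccc2)cc(OCc2ccccc2)c1C(=O)OCc1ccccc1 | intermediate
30 | 2,4-bis(benzyloxy)-6-methylbenzoic acid | Cc1cc(OCc2ccccc2)cc(OCc2ccccc2)c1C(=O)O | intermediate
31 | 2-(ArCD-methyl)-6-iodo-3-methoxy-5-(triisopropylsilyloxy)phenol | COc1cc(O[Si](C(C)C)(C(C)C)C(C)C)c(I)c(O)c1Cc1c(OC)cc(OCc2ccccc2)c(C(=O)c2c(C)cc(OCc3ccccc3)cc2OC)c1OCc1ccccc1 | intermediate
32 | 2,4-bis(benzyloxy)-6-methylbenzoyl chloride | Cc1cc(OCc2ccccc2)cc(OCc2ccccc2)c1C(Cl)=O | intermediate
33 | 2-(ArCD-methyl)-6-iodo-3-methoxy-5-(triisopropylsilyloxy)phenyl 2,4-bis(benzyloxy)-6-methylbenzoate | COc1cc(O[Si](C(C)C)(C(C)C)C(C)C)c(I)c(OC(=O)c2c(C)cc(OCc3ccccc3)cc2OCc2ccccc2)c1Cc1c(OC)cc(OCc2ccccc2)c(C(=O)c2c(C)cc(OCc3ccccc3)cc2OC)c1OCc1ccccc1 | intermediate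
34 | 2-(ArCD-methyl)-6-lithio-3-methoxy-5-(triisopropylsilyloxy)phenyl 2,4-bis(benzyloxy)-6-methylbenzoate | COc1cc(O[Si](C(C)C)(C(C)C)C(C)C)c([Li])c(OC(=O)c2c(C)cc(OCc3ccccc3)cc2OCc2ccccc2)c1Cc1c(OC)cc(OCc2ccccc2)c(C(=O)c2c(C)cc(OCc3ccccc3)cc2OC)c1OCc1ccccc1 | intermediate
35 | [2,4-bis(benzyloxy)-6-methylphenyl][3-(ArCD-methyl)-2-hydroxy-4-methoxy-6-(triisopropylsilyloxy)phenyl]methanone | COc1cc(O[Si](C(C)C)(C(C)C)C(C)C)c(C(=O)c2c(C)cc(OCc3ccccc3)cc2OCc2ccccc2)c(O)c1Cc1c(OC)cc(OCc2ccccc2)c(C(=O)c2c(C)cc(OCc3ccccc3)cc2OC)c1OCc1ccccc1 | intermediate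
36 | [2,4-bis(benzyloxy)-6-methylphenyl][3-(ArCD-methyl)-2,6-dihydroxy-4-methoxyphenyl]methanone | COc1cc(O)c(C(=O)c2c(C)cc(OCc3ccccc3)cc2OCc2ccccc2)c(O)c1Cc1c(OC)cc(OCc2ccccc2)c(C(=O)c2c(C)cc(OCc3ccccc3)cc2OC)c1OCc1ccccc1 | intermediate
37 | (2,4-dihydroxy-6-methylphenyl)[2,6-dihydroxy-3-{[2,4-dihydroxy-3-(4-hydroxy-2-methoxy-6-methylbenzoyl)-6-methoxyphenyl]methyl}-4-methoxyphenyl]methanone | COc1cc(O)c(C(=O)c2c(C)cc(O)cc2O)c(O)c1Cc1c(OC)cc(O)c(C(=O)c2c(C)cc(O)cc2OC)c1O | target

## Step count and least certain steps

Total: 19 steps. Longest linear sequence: 15 steps (steps 1, 2, 3, 5, 6, 7, 8, 9, 10, 11, 13, 16, 17, 18, 19).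

**Step 13 (key step).** The pairing of a 3-alkoxy-4-alkylcyclobutenone with a C-silyl ynol ether is not covered by existing examples. The silyl group on the attacking alkyne carbon may slow the [2+2] union enough for dimerisation of the vinylketene or its reclosure to dominate. The silyl-substituted dienylketene may be slow to reach the geometry needed for closure. The trimethylsilyl group may be lost by protodesilylation next to the new phenol.

The fallback gives up the ring construction for a directed one-carbon union. It sets out from 10 (with 8 and 32) and returns at 37.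
- Acylation of 8 with 32, as in step 5, would give [2,4-bis(benzyloxy)-6-methylphenyl][4-methoxy-2,6-bis(methoxymethoxy)phenyl]methanone F1.
- Acid methanolysis would free the ring A–B diol [2,4-bis(benzyloxy)-6-methylphenyl](2,6-dihydroxy-4-methoxyphenyl)methanone F2.
- Mannich aminomethylation of 10 (aqueous CH2O, Me2NH, EtOH) at one of its two equivalent ring C positions would give [4-(benzyloxy)-2-methoxy-6-methylphenyl]{3-[(dimethylamino)methyl]-2,6-dihydroxy-4-methoxyphenyl}methanone F3.
- Heating F3 with an excess of F2 (dioxane, reflux) would expel dimethylamine to the ring C ortho-quinone methide 2-[4-(benzyloxy)-2-methoxy-6-methylbenzoyl]-3-hydroxy-5-methoxy-6-methylidenecyclohexa-2,4-dien-1-one F4. One of the two equivalent nucleophilic carbons of F2 would capture it to give the tribenzyl ether of the target F5.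
- Hydrogenolysis as in step 19 then gives 37.

The weakness of this fallback is self-condensation of F3 through its remaining free ring C position, which the excess of F2 is meant to suppress.

**Step 16.** Substitution at the unsubstituted a2 (para to the free hydroxyl) or double iodination may compete with ipso attack at a4. The fallback replaces electrophilic halogenation by a phenol-directed formylation. It sets out from 28 and returns at 35.
- Protodesilylation (CF3CO2H, CH2Cl2, 0 °C) would give 2-(ArCD-methyl)-3-methoxy-5-(triisopropylsilyloxy)phenol F6.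
- Magnesium-mediated ortho-formylation (MgCl2, Et3N, paraformaldehyde, THF, reflux) can only reach a4, the one free position ortho to the hydroxyl, and would give 3-(ArCD-methyl)-2-hydroxy-4-methoxy-6-(triisopropylsilyloxy)benzaldehyde F7.
- Orcinol would be benzylated to 1,3-bis(benzyloxy)-5-methylbenzene F8 and brominated with NBS to 1,5-bis(benzyloxy)-2-bromo-3-methylbenzene F9.
- Bromine–lithium exchange (n-BuLi, THF, −78 °C) would give [2,4-bis(benzyloxy)-6-methylphenyl]lithium F10. Two equivalents would add to F7 to give racemic [2,4-bis(benzyloxy)-6-methylphenyl][3-(ArCD-methyl)-2-hydroxy-4-methoxy-6-(triisopropylsilyloxy)phenyl]methanol F11.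
- Oxidation with Dess–Martin periodinane would give 35, which fluoride converts into 36.

**Step 18.** The alkyllithium may add to K2 or to the ester carbonyl, or the aryllithium may be quenched by proton transfer from the ring B methyl group before the acyl shift. The preceding esterification (step 17), which must join two di-ortho-substituted partners, may also be slow. The fallback avoids both the ester and the migration. It sets out from 31 and returns at 35.
- Protection (MOMCl, iPr2NEt) would give {[4-(ArCD-methyl)-2-iodo-5-methoxy-3-(methoxymethoxy)phenyl]oxy}triisopropylsilane F12.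
- Iodine–lithium exchange (n-BuLi, THF, −78 °C) would give the corresponding aryllithium {[4-(ArCD-methyl)-2-lithio-5-methoxy-3-(methoxymethoxy)phenyl]oxy}triisopropylsilane F13.
- Acylation of F13 with 32, the reaction type of step 5, would give [2,4-bis(benzyloxy)-6-methylphenyl][3-(ArCD-methyl)-4-methoxy-2-(methoxymethoxy)-6-(triisopropylsilyloxy)phenyl]methanone F14.
- Mild acid methanolysis of the acetal would give 35.

**Step 11.** Dimerisation of the monoalkylketene and evaporative loss of the low-boiling alkyne may leave little cycloadduct. The fallback uses a more electrophilic, less dimerisation-prone haloketene. It sets out from 14 and returns at 19.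
- Enolate chlorination (LDA, THF, −78 °C; NCS) would give racemic ethyl 2-chloro-3-(ArCD)propanoate F15.
- Cold saponification (LiOH, 0 °C) would give racemic 2-chloro-3-(ArCD)propanoic acid F16.
- Oxalyl chloride would give racemic 2-chloro-3-(ArCD)propanoyl chloride F17.
- Et3N in the presence of 16 would generate the alkylchloroketene 2-chloro-3-(ArCD)prop-1-en-1-one F18, which would be trapped as racemic 4-chloro-3-methoxy-4-(ArCD-methyl)cyclobut-2-en-1-one F19.
- Reductive dechlorination (zinc dust, AcOH, TMEDA, EtOH) would give 19.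

**Step 19.** Over-reduction of the diaryl ketones to carbinols or methylene groups, or incomplete cleavage at the hindered positions, may accompany the hydrogenolysis. The fallback replaces hydrogen by a Lewis acid with a cation scavenger. It sets out from 36 and returns at 37: BCl3 and pentamethylbenzene in CH2Cl2 at −78 °C would remove the benzyl groups, the low temperature sparing the methyl ether ortho to K2, and no new compound is made on the way.

## Further compounds

F1 | step 13 | [2,4-bis(benzyloxy)-6-methylphenyl][4-methoxy-2,6-bis(methoxymethoxy)phenyl]methanone | COCOc1cc(OC)cc(OCOC)c1C(=O)c1c(C)cc(OCc2ccccc2)cc1OCc1ccccc1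
F2 | step 13 | [2,4-bis(benzyloxy)-6-methylphenyl](2,6-dihydroxy-4-methoxyphenyl)methanone | COc1cc(O)c(C(=O)c2c(C)cc(OCc3ccccc3)cc2OCc2ccccc2)c(O)c1
F3 | step 13 | [4-(benzyloxy)-2-methoxy-6-methylphenyl]{3-[(dimethylamino)methyl]-2,6-dihydroxy-4-methoxyphenyl}methanone | COc1cc(O)c(C(=O)c2c(C)cc(OCc3ccccc3)cc2OC)c(O)c1CN(C)C
F4 | step 13 | 2-[4-(benzyloxy)-2-methoxy-6-methylbenzoyl]-3-hydroxy-5-methoxy-6-methylidenecyclohexa-2,4-dien-1-one | C=C1C(=O)C(C(=O)c2c(C)cc(OCc3ccccc3)cc2OC)=C(O)C=C1OC
F5 | step 13 | tribenzyl ether of the target (ring B dibenzylated, ring D monobenzylated, rings A and C free) | COc1cc(O)c(C(=O)c2c(C)cc(OCc3ccccc3)cc2OCc2ccccc2)c(O)c1Cc1c(OC)cc(O)c(C(=O)c2c(C)cc(OCc3ccccc3)cc2OC)c1O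
F6 | step 16 | 2-(ArCD-methyl)-3-methoxy-5-(triisopropylsilyloxy)phenol | COc1cc(O[Si](C(C)C)(C(C)C)C(C)C)cc(O)c1Cc1c(OC)cc(OCc2ccccc2)c(C(=O)c2c(C)cc(OCc3ccccc3)cc2OC)c1OCc1ccccc1
F7 | step 16 | 3-(ArCD-methyl)-2-hydroxy-4-methoxy-6-(triisopropylsilyloxy)benzaldehyde | COc1cc(O[Si](C(C)C)(C(C)C)C(C)C)c(C=O)c(O)c1Cc1c(OC)cc(OCc2ccccc2)c(C(=O)c2c(C)cc(OCc3ccccc3)cc2OC)c1OCc1ccccc1
F8 | step 16 | 1,3-bis(benzyloxy)-5-methylbenzene | Cc1cc(OCc2ccccc2)cc(OCc2ccccc2)c1
F9 | step 16 | 1,5-bis(benzyloxy)-2-bromo-3-methylbenzene | Cc1cc(OCc2ccccc2)cc(OCc2ccccc2)c1Br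
F10 | step 16 | [2,4-bis(benzyloxy)-6-methylphenyl]lithium | [Li]c1c(C)cc(OCc2ccccc2)cc1OCc1ccccc1
F11 | step 16 | racemic [2,4-bis(benzyloxy)-6-methylphenyl][3-(ArCD-methyl)-2-hydroxy-4-methoxy-6-(triisopropylsilyloxy)phenyl]methanol | COc1cc(O[Si](C(C)C)(C(C)C)C(C)C)c(C(O)c2c(C)cc(OCc3ccccc3)cc2OCc2ccccc2)c(O)c1Cc1c(OC)cc(OCc2ccccc2)c(C(=O)c2c(C)cc(OCc3ccccc3)cc2OC)c1OCc1ccccc1
F12 | step 18 | {[4-(ArCD-methyl)-2-iodo-5-methoxy-3-(methoxymethoxy)phenyl]oxy}triisopropylsilane | COCOc1c(I)c(O[Si](C(C)C)(C(C)C)C(C)C)cc(OC)c1Cc1c(OC)cc(OCc2ccccc2)c(C(=O)c2c(C)cc(OCc3ccccc3)cc2OC)c1OCc1ccccc1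
F13 | step 18 | {[4-(ArCD-methyl)-2-lithio-5-methoxy-3-(methoxymethoxy)phenyl]oxy}triisopropylsilane | COCOc1c([Li])c(O[Si](C(C)C)(C(C)C)C(C)C)cc(OC)c1Cc1c(OC)cc(OCc2ccccc2)c(C(=O)c2c(C)cc(OCc3ccccc3)cc2OC)c1OCc1ccccc1
F14 | step 18 | [2,4-bis(benzyloxy)-6-methylphenyl][3-(ArCD-methyl)-4-methoxy-2-(methoxymethoxy)-6-(triisopropylsilyloxy)phenyl]methanone | COCOc1c(C(=O)c2c(C)cc(OCc3ccccc3)cc2OCc2ccccc2)c(O[Si](C(C)C)(C(C)C)C(C)C)cc(OC)c1Cc1c(OC)cc(OCc2ccccc2)c(C(=O)c2c(C)cc(OCc3ccccc3)cc2OC)c1OCc1ccccc1
F15 | step 11 | racemic ethyl 2-chloro-3-(ArCD)propanoate | CCOC(=O)C(Cl)Cc1c(OC)cc(OCc2ccccc2)c(C(=O)c2c(C)cc(OCc3ccccc3)cc2OC)c1OCc1ccccc1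
F16 | step 11 | racemic 2-chloro-3-(ArCD)propanoic acid | OC(=O)C(Cl)Cc1c(OC)cc(OCc2ccccc2)c(C(=O)c2c(C)cc(OCc3ccccc3)cc2OC)c1OCc1ccccc1
F17 | step 11 | racemic 2-chloro-3-(ArCD)propanoyl chloride | ClC(=O)C(Cl)Cc1c(OC)cc(OCc2ccccc2)c(C(=O)c2c(C)cc(OCc3ccccc3)cc2OC)c1OCc1ccccc1
F18 | step 11 | 2-chloro-3-(ArCD)prop-1-en-1-one (alkylchloroketene) | O=C=C(Cl)Cc1c(OC)cc(OCc2ccccc2)c(C(=O)c2c(C)cc(OCc3ccccc3)cc2OC)c1OCc1ccccc1
F19 | step 11 | racemic 4-chloro-3-methoxy-4-(ArCD-methyl)cyclobut-2-en-1-one | COC1=CC(=O)C1(Cl)Cc1c(OC)cc(OCc2ccccc2)c(C(=O)c2c(C)cc(OCc3ccccc3)cc2OC)c1OCc1ccccc1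
F0 | step 19 | none | none
A1 | alternative 1 | tert-butyl 3-[3-(ArCD-methyl)-2,6-bis(benzyloxy)-4-methoxyphenyl]-3-oxopropanoate | COc1cc(OCc2ccccc2)c(C(=O)CC(=O)OC(C)(C)C)c(OCc2ccccc2)c1Cc1c(OC)cc(OCc2ccccc2)c(C(=O)c2c(C)cc(OCc3ccccc3)cc2OC)c1OCc1ccccc1
A2 | alternative 1 | 3,5-bis(benzyloxy)-2-(trimethylsilyl)phenyl trifluoromethanesulfonate | C[Si](C)(C)c1c(OCc2ccccc2)cc(OCc2ccccc2)cc1OS(=O)(=O)C(F)(F)F
A3 | alternative 1 | heptabenzyl ether of the target with a tert-butoxycarbonylmethyl group in place of the ring B methyl | COc1cc(OCc2ccccc2)c(C(=O)c2c(CC(=O)OC(C)(C)C)cc(OCc3ccccc3)cc2OCc2ccccc2)c(OCc2ccccc2)c1Cc1c(OC)cc(OCc2ccccc2)c(C(=O)c2c(C)cc(OCc3ccccc3)cc2OC)c1OCc1ccccc1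
A4 | alternative 2 | 1-[3-(ArCD-methyl)-2,6-bis(benzyloxy)-4-methoxyphenyl]octane-1,3,5,7-tetraone | CC(=O)CC(=O)CC(=O)CC(=O)c1c(OCc2ccccc2)cc(OC)c(Cc2c(OC)cc(OCc3ccccc3)c(C(=O)c3c(C)cc(OCc4ccccc4)cc3OC)c2OCc2ccccc2)c1OCc1ccccc1
A5 | alternative 2 | pentabenzyl ether of the target with both ring B hydroxyls free | COc1cc(OCc2ccccc2)c(C(=O)c2c(C)cc(O)cc2O)c(OCc2ccccc2)c1Cc1c(OC)cc(OCc2ccccc2)c(C(=O)c2c(C)cc(OCc3ccccc3)cc2OC)c1OCc1ccccc1
A6 | alternative 3 | 3-({2,4-bis(benzyloxy)-3-[2,4-bis(benzyloxy)-6-methylbenzoyl]-6-methoxyphenyl}methyl)-6-{2-[4-(benzyloxy)-2-methoxy-6-methylphenyl]-2-oxoethyl}-4-methoxy-2H-pyran-2-one | COC1=C(Cc2c(OC)cc(OCc3ccccc3)c(C(=O)c3c(C)cc(OCc4ccccc4)cc3OCc3ccccc3)c2OCc2ccccc2)C(=O)OC(CC(=O)c2c(C)cc(OCc3ccccc3)cc2OC)=C1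
A7 | alternative 3 | pentabenzyl ether of the target with both ring C hydroxyls free | COc1cc(O)c(C(=O)c2c(C)cc(OCc3ccccc3)cc2OC)c(O)c1Cc1c(OC)cc(OCc2ccccc2)c(C(=O)c2c(C)cc(OCc3ccccc3)cc2OCc2ccccc2)c1OCc1ccccc1
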